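Raising [E] from 0.960 M to 2.90 M in the blue run lifted the X at the last reading further than raising [Q] to 1.60 M in the green run did: 0.513 M against 0.340 M, from 0.238 M in the red run.

| setting | red | ochre | blue | green | violet |
|---|---|---|---|---|---|
| Q | 0.800 M | 0.320 M | 0.800 M | 1.60 M | 1.60 M |
| E | 0.960 M | 0.480 M | 2.90 M | 0.960 M | 1.90 M |
| time |  |  |  |  | 18 min |

- red run (time / min: [X] / M): 3.0: 0.139; 6.0: 0.186; 9.0: 0.213; 12: 0.216; 15: 0.230; 18: 0.238
- ochre run (time / min: [X] / M): 3.0: 0.037; 6.0: 0.028; 9.0: 0.043; 12: 0.079; 15: 0.065; 18: 0.066
- blue run (time / min: [X] / M): 3.0: 0.412; 6.0: 0.480; 9.0: 0.484; 12: 0.507; 15: 0.498; 18: 0.513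
- green run (time / min: [X] / M): 3.0: 0.233; 6.0: 0.279; 9.0: 0.314; 12: 0.327; 15: 0.335; 18: 0.340

(readings scatter by 0.01 M)

- Overall: Q + E -> X.
- Constant volume, constant temperature.
- "The second partner" is E.
- An order is taken over about fifteen percent of the charge, up and down.

- the exponent of [E] in the starting rate at the charge of the red run (at the point where two percent of the Q have become X)
- the exponent of [Q] in the starting rate at the charge of the red run (at the point where two percent of the Q have become X) (one fixed amount of X, the same in the runs compared)
- X in the violet run at 18 min, as a share of the Q charged

The red run rose by just 0.00800 M over its last interval, with 0.562 M of its charged Q and 0.722 M of its E not accounted for by X. I therefore took the working hypothesis that Q leaves by a route without E, in competition with the route to X. That made the useful number a selectivity: the end odds, X at the last reading over charged Q not found as X. These were 0.423 in the red run, 1.79 in the blue run and 0.270 in the green run.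

The violet run has the Q charge of the green run and more E, so I needed one thing: how the odds scale with [E]. I solved two extremes. If the route to X is first order in [E], the odds scale with [E] to the first power, and the violet share is 34.8%. If that route is second order in [E], they scale with its square, and the share is 51.4%. The red and blue runs share a Q charge, so they give 1.30 for the end exponent n, the slope of ln(odds) against ln[E] at one Q charge, which lies between the extremes. Carried from the green run to the violet run, it gave odds of 0.657, a share of 39.6%.

The forecast, holding that “high Q is partly tied up or self-inhibiting”, gave 1.1 for the [E] exponent, 0.8 for the [Q] exponent and 39.5% for the violet share.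

The violet run gave 39.7%. At equal X made, the blue run's rate stood 4.3 times the red run's, with starting exponents of 1.3 in [E] and 1.0 in [Q].

    Q + E → X (0.08220 L mol⁻¹ min⁻¹)
    Q + 2 E → X + E (0.01818 L² mol⁻² min⁻¹)
    Q → Ja (0.09720 min⁻¹)
    2 Q → Lx (0.1236 L mol⁻¹ min⁻¹)

The red and green runs gave an end exponent in the Q charge of −0.650. Together with n, it took the red odds to 0.312 for the ochre run, which means 0.0760 M of X at 18 min, where the ochre reading was 0.066 M.

(The numbers in the tables were generated by integration with made-up constants; the scatter is artificial.)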